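As the chemist answering for the new flasks, I began with the earlier runs.

| setting | south-east | south-west | north-east | south | alder | elm | ash | oak |
|---|---|---|---|---|---|---|---|---|
| starting material | 0.10 M | 0.14 M | 0.22 M | 0.10 M | 0.10 M (in portions, 3, over 2.5 d) | 0.10 M | 0.10 M (fed, over 2.5 d) | 0.10 M |
| second nucleophile | 1.8 equiv | 1.8 equiv | 1.8 equiv | 2.7 equiv | 1.80 equiv | 1.80 equiv (fed, over 2.5 d) | 1.80 equiv | 1.80 equiv |
| gas | 18 mM (held) | 18 mM (held) | 18 mM (held) | 18 mM (held) | 18 mM (held) | 18 mM (held) | 18 mM (held) | 18 mM (held) |
| remark | run made earlier | run made earlier | run made earlier | run made earlier | first portion at the start, last at 2.5 d | all else is in the flask from the start; the feed brings no volume worth counting | all else is in the flask from the start; the feed brings no volume worth counting | everything together at the start |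
| time |  |  |  |  | 3.0 d | 3.0 d | 3.0 d | 3.0 d |

- south-east (time / h: other capture product / %, target / %, starting material / %): 3.00: 26.0, 1.0, 72.2; 8.00: 54.7, 2.9, 40.0; 20.0: 81.0, 7.4, 10.9; 40.0: 85.8, 11.6, 1.5
- south-west (time / h: other capture product / %, target / %, starting material / %): 3.00: 25.7, 0.9, 72.7; 8.00: 55.7, 1.2, 40.8; 20.0: 82.6, 6.8, 11.4; 40.0: 89.6, 9.3, 0.6
- north-east (time / h: other capture product / %, target / %, starting material / %): 10.0: 64.4, 1.9, 33.4; 20.0: 84.5, 3.2, 10.8; 30.0: 91.1, 5.2, 3.5; 40.0: 92.0, 7.0, 1.1
- south (time / h: other capture product / %, target / %, starting material / %): 3.00: 26.4, 0.8, 72.1; 8.00: 55.7, 3.8, 41.2; 20.0: 81.1, 7.3, 11.4; 40.0: 87.6, 10.4, 0.8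

(scatter of a reading: 0.5 percentage points)

- the flask with the highest amount of other capture product, in percent of the starting material charged ("all alike" if they lie within 1.5 percentage points) (alder / elm / ash / oak / all alike)
- final other capture product, as a percentage of the starting material charged, in alder
- final other capture product, as a percentage of the starting material charged, in elm
- final other capture product, as a percentage of the starting material charged, in ash
- final other capture product, as a percentage of the starting material charged, in oak

- at the start none of first nucleophile is dissolved
- candidate steps: second nucleophile <-> dormant form; starting material -> intermediate; 2 first nucleophile -> homo dimer; gas <-> first nucleophile; second nucleophile + intermediate -> other capture product; first nucleophile + intermediate -> target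

I ordered what they showed from fast to slow.

1. Intermediate: in the south-east run at 3.00 h, the readings summed to 99.2 %, so very little stood as intermediate.

2. Starting material: south-east held 10.9 % at 20.0 h and north-east 10.8 % at 20.0 h, so its first-order constant k_A did not follow the charge. I read k_A = 0.111 h⁻¹. At 0.10 M, intermediate therefore starts forming at 0.0111 M h⁻¹.

3. First nucleophile: it starts undissolved. At 40.0 h, target was 0.0116 M in south-east and 0.0154 M in north-east, on 2.20 times the charge. That looked like a supply from the gas rather than a share of the charge. I defined the supply rate s, the first nucleophile delivered per hour, and read it from north-east target over time: 3.85 × 10⁻⁴ M h⁻¹. Over 3.0 d, s comes to 27.7 % of a 0.10 M charge, which is a rough estimate of target and not a bound.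

4. Elm: its feed f is 0.00300 M h⁻¹. At the start of elm, intermediate forms faster than both nucleophiles arrive, but that rate falls as starting material goes. As a crude estimate, I took the two arrival rates as the shares of capture, which gives other capture product f/(f+s) = 88.6 %.

The forecast named oak highest, giving alder 60 %, elm 33 %, ash 63 % and oak 86.5 %. On elm it held that “second nucleophile is scarce during the early conversion, so other falls to about 33%”; there my split differed.

The flasks gave alder 63.3 %, elm 82.7 %, ash 67.2 % and oak 86.6 %, with oak highest.

    second nucleophile ⇌ dormant form (K = 0.820, k = 0.00860 h⁻¹)
    starting material → intermediate (k = 0.110 h⁻¹)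
    2 first nucleophile → homo dimer (k = 1.80 M⁻¹ h⁻¹)
    gas ⇌ first nucleophile, rate k4*(csat - [first nucleophile]) (kL = 0.0270 h⁻¹)
    second nucleophile + intermediate → other capture product (k = 59.0 M⁻¹ h⁻¹)
    first nucleophile + intermediate → target (k = 1700 M⁻¹ h⁻¹)

In elm, f stood at 7.79 times s, and the split of 88.6 % lay 5.9 percentage points above the 82.7 % found. Target in elm stood at 17.3 %, with 44 % of the second nucleophile left at 3.00 d, so the feed had not all been captured on arrival.

For the neighbour like alder with 0.040 M of starting material, s comes to 69.3 % of its charge over 3.0 d, so by this estimate target could lead. It gave 53.8 % target against 36.8 % other capture product, and target held most.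

Readings and results were computed on assumed constants; scatter was added.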